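(The runs are calculated for substances that don't exist; the scatter is artificial.)

A stirred vessel of constant volume takes Ja and Jb; Je forms, Jc appears on the way, and the six new flasks differ in how Ja and Jb go in and how cold they stand.

| flask | Ja | Jb | temperature | remark | time |
|---|---|---|---|---|---|
| larch | 0.10 M | 0.20 M | −5 °C | run made earlier |  |
| ash | 0.050 M | 0.20 M | 6 °C | run made earlier |  |
| alder | 0.20 M | 0.20 M | −5 °C | run made earlier |  |
| elm | 0.10 M | 0.40 M | 6 °C | run made earlier |  |
| delta | 0.10 M | 0.200 M (fed, over 40 min) | 0 °C | all else is in the flask from the start; the feed brings no volume worth counting | 4.0 h |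
| eta | 0.10 M | 0.200 M |  | everything together at the start at −20 °C, warmed to 0 °C at 2.5 h | 4.0 h |
| epsilon | 0.10 M (fed, over 2.5 h) | 0.200 M |  | the addition at −20 °C, then warmed to 0 °C; the feed brings no volume worth counting | 4.0 h |
| theta | 0.10 M | 0.200 M (fed, over 2.5 h) | 0 °C | all else is in the flask from the start; the feed brings no volume worth counting | 4.0 h |
| zeta | 0.10 M | 0.200 M | 0 °C | everything together at the start | 4.0 h |
| beta | 0.10 M (fed, over 2.5 h) | 0.200 M | 0 °C | all else is in the flask from the start; the feed brings no volume worth counting | 4.0 h |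

- larch (time / h: Jc / %, Je / %): 0.500: 17.8, 59.0; 1.33: 9.9, 72.6; 2.50: 7.9, 74.2; 4.00: 8.2, 74.6
- ash (time / h: Jc / %, Je / %): 0.417: 4.3, 80.3; 0.833: 3.3, 81.1; 2.00: 3.1, 81.3; 5.00: 3.6, 81.5
- alder (time / h: Jc / %, Je / %): 0.417: 34.6, 40.6; 0.833: 28.7, 49.9; 2.00: 26.4, 53.5; 5.00: 27.1, 52.2
- elm (time / h: Jc / %, Je / %): 0.667: 0.1, 95.6; 1.50: 0.4, 95.0; 3.00: 1.5, 95.9; 5.00: 0, 95.6

(scatter of a reading: 0.5 percentage points)

- a species is counted by the Ja in it: one Jc counts as two

- which flask leads in amount of Jc, in percent of the Ja charged ("all alike" within 1.5 percentage points) (delta / eta / epsilon / theta / zeta / beta / all alike)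
- how much Jc is there at the end, in percent of the Ja charged: delta
- how much Jc is there at the end, in percent of the Ja charged: eta
- how much Jc is there at the end, in percent of the Ja charged: epsilon
- how much Jc is there at the end, in percent of the Ja charged: theta
- how much Jc is there at the end, in percent of the Ja charged: zeta
- how much Jc is there at the end, in percent of the Ja charged: beta

At the last reading of a run, what is neither Je nor Jc counts as free Ja. From this comes the parking constant, [Jc] over the square of [Ja], with each Jc counted as one molecule. It reads 15.8 /M in alder at −5 °C and 16.2 /M in ash at 6 °C, both readings with their scatter. Jc thus acts as a resting state of Ja: the Ja not turned into Je divides between free Ja and Jc by this constant. By my own reckoning, a charge of 0.10 M with no Je made would hold 57.4% as Jc, and that ceiling is the one figure reckoned here before the result.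

The forecast puts beta first with 44% of Jc, which is less than that ceiling, because in beta “Jb dies before most Ja arrives”. For the others it gives 10% in delta, 10% in theta, 10% in zeta, 5.5% in eta and 11% in epsilon.

The flasks give beta first, with 44.6% of Jc, more than any other. Delta, theta and zeta each give 10.6%, eta gives 5.77% and epsilon 12.8%.

    2 Ja ⇌ Jc, settled at all times (K = 15.0 /M, ΔH = 0 kJ/mol)
    Ja + Jb → Je (k = 0.0150 /M/s, Ea = 62.0 kJ/mol)
    Jb → Jd (k = 8.40 × 10⁻⁴ /s, Ea = 77.0 kJ/mol)
    (constants at 0 °C)

In beta at 0.205 h, Jb was going to Jd 14 times as fast as into Je, and its half-life by that loss, 0.23 h, is far shorter than the feed of 2.5 h. Beta ends with Jb at 0% and Je at 16.8%, and the parking constant then turns that Je into 45.3% of Jc, beside the 44.6% found. A flask like beta kept at 15 °C ends with 3.14% of Je, which the same constant turns into 55.1% of Jc, beside the 54.3% found there.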